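The readings are calculated with made-up constants, and the scatter is random.

What is easy to read first? On Monday's run, target stands at 84 % after 0.417 min, so by that reading a fraction 16.0 % of the starting material remains.

| flask | starting material | second substrate | free catalyst | remark |
|---|---|---|---|---|
| Monday's | 0.35 M | 1.4 M | 3.5 mM | run made earlier |
| Saturday's | 0.52 M | 1.4 M | 3.5 mM | run made earlier |
| flask | 0.70 M | 1.40 M | 3.5 mM |  |

| Monday's: time / min | Monday's: target / % | Saturday's: time / min | Saturday's: target / % |
|---|---|---|---|
| 0.417 | 84 | 0.417 | 82 |
| 0.833 | 97 | 0.833 | 98 |
| 1.33 | 98 | 1.33 | 102 |
| 1.50 | 102 | 1.50 | 100 |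
| 2.00 | 99 | 2.00 | 100 |
| 2.50 | 99 | 2.50 | 98 |
| 3.00 | 100 | 3.00 | 101 |

(standard deviation of a reading: 1.5 percentage points)

1. factor on the rate of making target when 30 % of the starting material are converted if free catalyst is charged twice over
2. factor on the rate when 30 % of the starting material are converted if free catalyst is charged at 20 mM instead

- no earlier run changes the charge of free catalyst; that part of a forecast is a guess

Treat this as one exponential decay. From Monday's first reading, 0.228 min is the time constant tau of the fraction of starting material left, at this charge of second substrate and free catalyst.

Is one reading enough? Test it on Saturday's run, which has a higher charge of starting material: tau predicts 97.4 % target at 0.833 min, and the reading is 98 %. So within the scatter of 1.5 percentage points the fraction falls at the same pace on both runs, which is pseudo-first-order behaviour, and I carry tau to the new flask.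

What does the question ask of tau? With the charge of starting material held and at a fixed conversion, the fraction left is the same, so the factor on the rate is the factor on 1/tau.

And the weak spot? No run varies the catalyst, so this part is a guess. If 1/tau follows the charge of free catalyst, the factors are 2.00 and 5.71. For catalyst held mostly in an inactive pair, the working part goes as the square root of the charge, which gives 1.41 and 2.39. I commit to the middle of each span on a log scale: 1.68 and 3.70.

The forecast stands higher than my figures, at 1.9 (1.35 to 2.3) and 5 (2.3 to 8): “I shade them slightly downward and keep the ranges wide”.

The simulation gives 1.54 and 2.82.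

    starting material + free catalyst ⇌ catalyst intermediate A (K = 1.10 M⁻¹, k = 181 M⁻¹ s⁻¹)
    second substrate + free catalyst ⇌ catalyst intermediate B (K = 1.28 M⁻¹, k = 44.9 M⁻¹ s⁻¹)
    2 free catalyst ⇌ resting dimer, settled at all times (K = 3030 M⁻¹)
    catalyst intermediate A → free catalyst + target (k = 319 s⁻¹)
    catalyst intermediate B → free catalyst + second product (k = 6.28 s⁻¹)

The flask reaches 30 % conversion at 0.0876 min, against 0.0813 min reckoned from tau. By its forward rate alone, the step of second substrate with free catalyst gives free catalyst a half-life of 0.023 s at 3.00 min in the flask, far shorter than tau. At 0.300 min the flask holds more of its catalyst as resting dimer, the resting state, than in any other form: 58.6 %, against 23.5 % as catalyst intermediate B, 16.6 % as free catalyst and 1.27 % as catalyst intermediate A.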